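Shorthand used throughout: Ar = 3-methoxy-4-[(triisopropylsilyl)oxy]phenyl; "Ar-methoxy" = ArCH2O–, "Ar-methyl" = ArCH2–, "Ar-methylidene" = ArCH=. Ring positions are those of the oxolane of the target: O1, C2 (aryl), C3, C4, C5.

## Analysis of the target

The target is a monocyclic 2,3,4-trisubstituted oxolane of the lariciresinol type. C2 carries a 4-hydroxy-3-methoxyphenyl group, C3 an acyloxymethyl group, C4 a 4-hydroxy-3-methoxybenzyl group, and C5 is an unsubstituted methylene. The three ring stereocentres are contiguous, (2R,3S,4S): the C2 aryl is trans to the C3 side chain, and the C3 and C4 side chains are cis, so the benzyl group lies on the face opposite to the C2 aryl. A fourth stereocentre, (R), sits in the 2-methylbutanoyl residue; it is remote from the ring, is best bought, and, being alpha to an ester carbonyl, must not meet strong base. The sensitive groups are the two free guaiacol phenols (oxidation), the ester, and above all the C2–O1 bond: it is a benzylic ether para to an oxygen donor, so acid ionises it, which epimerises C2 or lets the C4 benzyl ring close onto C2 to an aryltetralin. The synthesis is hard because the 3,4-cis relation is the less stable one, because C2 has to be set absolutely without a neighbouring handle, and because the two identical arenes are attached in different ways (directly, and through CH2). The strategy rests on the C2–H bond: it is benzylic and alpha to O1, hence a good hydride donor towards an electrophilic carbene, so the C2–C3 bond can be made on a plain unsymmetrical dibenzyl-type ether while C4 is kept as an sp2 benzylidene carbon.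

## Retrosynthetic reasoning

21 ⇒ 20. The O–Si bonds are cut last. Free guaiacols would interfere with alkoxide, organometallic and carbenoid chemistry, and silyl ethers that leave under buffered fluoride spare the ester, its alpha stereocentre and the acid-labile C2–O1 bond.

20 ⇒ 19. The two C–H bonds at C4 and at the benzylic carbon are removed, which turns C4 into the sp2 carbon of the (Z)-benzylidene compound 19. No C–C bond is cut here; C4 is set last, on a ring that already carries C2 and C3. The forward hydrogenation has to add to the face away from the adjacent C3 side chain and must not cleave the allylic or benzylic C–O bonds.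

19 ⇒ 17 + 18. The ester C–O bond is cut, so the acyl stereocentre comes with acid 18. Acylation is placed before the hydrogenation because it enlarges the C3 substituent that steers it. Alcohol 17 comes from ester 16 by reduction; C3 is carried as an ester because that group is the acceptor of the carbenoid.

16 ⇒ 15. Only the configuration at C3 changes. The 2,3-trans ester 16 is the stable epimer, and the ring closure is expected to deliver the cis ester 15, so an equilibration is planned. It belongs at the ester stage, the only point at which C3–H is acidic.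

15 ⇒ 14 (key disconnection). The C2–C3 bond is cut so that C3 becomes a carbene carbon and C2 regains its hydrogen. This gives diazo ester 14, an achiral, linear ether. The cut is made here because C2–H is doubly activated, whereas every other ring bond would demand a preformed stereocentre. The gain is the ring and C2 in one catalytic step, with the two arenes told apart simply by the side of the ether oxygen they sit on. The forward reaction must choose one of two enantiotopic benzylic hydrogens.

14 ⇒ 13 ⇒ 10 + 11. The diazo group goes back to the activated methylene of 13. The bond between the alkene carbon and that methylene is then cut to give vinyl iodide 10 and the zinc enolate 12 made from 11. This puts the alkene geometry into a vinyl iodide that can be made stereospecifically.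

10 ⇒ 8. The C–I and C–H bonds across the alkene are removed to give alkyne 8. A syn addition places the arene and the CH2O branch cis, the geometry that keeps the styryl arene away from the later carbenoid carbon.

8 ⇒ 2 + 7; 7 ⇒ 5 + 6; 5 ⇒ 4 ⇒ 3; 2 ⇒ 1. The sp–sp2 bond and the ether C–O bond are cut. Both arenes then come from 1 and 3, which already carry the guaiacol pattern, and the three-carbon link comes from 6.

## Alternatives that were turned down

Alternative 1: Conjugate addition–aldol on a butenolide.
- Disconnection: the C3–CH2 bond and the C4–benzylidene bond, on a lactone whose carbonyl carbon is C5 of the target. The ring comes from (5R)-5-Ar-furan-2(5H)-one A2.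
- Forward key step: copper-catalysed addition of a silylmethyl Grignard reagent (a hydroxymethyl surrogate) to A2 anti to the aryl group, aldol capture of the enolate by aldehyde 4, and acetylation–elimination in the same flask. The product is the benzylidene lactone A1.
- For: two C–C bonds form in one operation by textbook chemistry. The 2,3-trans relation arises kinetically from anti addition, with no epimerisation step; on this point it is stronger than the chosen route.
- Against: the only stereocentre of A2 is benzylic and gamma to the carbonyl, so the basic medium can racemise it through the 2-oxyfuran. The ring is at the wrong oxidation level: the lactone carbonyl must be taken down to CH2 under Lewis-acidic hydride conditions next to the ionisable C2–O1 bond. The C–Si bond must be oxidised beside electron-rich arenes. Hydrogenation of A1 meets the same facial question and leaves a lactone alpha centre that can epimerise to the unwanted 3,4-trans isomer.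
- Comparison: about six steps follow A1, three of them redox corrections. The chosen route builds the ring at the right oxidation level and sets C2 by a catalyst on an achiral substrate.

Alternative 2: Radical cyclisation with aryl capture.
- Disconnection: C3–C4 and the CH2–aryl bond in one event. The precursors are (3S)-3-Ar-2-bromo-3-(prop-2-en-1-yloxy)propyl (2R)-2-methylbutanoate A4 (either bromide epimer) and aryl bromide 2.
- Forward key step: a nickel-catalysed reductive coupling with a metallic reductant. The C3 radical closes 5-exo on the allyl ether, and the primary radical is arylated at nickel. The product A3 is identical with 20.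
- For: it is the shortest route, giving ring, two C–C bonds and two stereocentres in one step, with no separate hydrogenation, and it is convergent in the bromide centre. The usual preferences of substituted hexenyl radicals (cis for a substituent on the radical carbon, trans for one on the next carbon) match the target. In step economy it is clearly stronger than the chosen route.
- Against: those preferences are modest biases of an early transition state, and both C3 and C4 depend on them with no later chance of correction. The precursor is a bromide with an alkoxy and an acyloxy group in beta positions, so two-electron reduction would eliminate, and the radical can undergo acyloxy migration. A4 itself needs a regio- and enantiocontrolled synthesis.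
- Comparison: the chosen route is longer but sets each stereocentre in its own step by a different element (catalyst, thermodynamics, facial shielding), so a poor result at one centre can be repaired without redesign.

Alternative 3: Gold carbene O–H insertion to an oxolan-3-one.
- Disconnection: the O1–C5 bond, with C4 as a ketone. The precursor is (1R,2S)-1-Ar-2-{[(4-methoxyphenyl)methoxy]methyl}but-3-yn-1-ol A6.
- Forward key step: gold-catalysed oxidation of the terminal alkyne by an amine N-oxide to an alpha-oxo gold carbene, into which the benzylic hydroxyl inserts. The product is the oxolan-3-one A5.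
- For: the step is mild and catalytic and belongs to a well-documented reaction class. C2 and C3 are set beforehand by acyclic control, C3 sits alpha to the ketone in the stable trans arrangement, and no diazo compound is needed. On these points it is stronger.
- Against: A5 holds no carbon of the benzyl group. The ketone must be olefinated with a basic benzylic ylide although its alpha centre is epimerisable and carries a beta alkoxy leaving group. The same hydrogenation as in the chosen route still follows. The oxidation is normally run with a strong acid additive, which the electron-rich benzylic alcohol A6 tolerates poorly. An extra protecting group has to be removed oxidatively next to guaiacol rings.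
- Comparison: the benzylidene stage is reached two to three steps later than by the chosen key step, which delivers ring, C2 and benzylidene together.

Key step: step 9

Assumption on the chemistry: Rh2(S-PTTL)4 is taken to give the (2R) series; should the insertion show the opposite sense, Rh2(R-PTTL)4 is used with no other change.
Assumption on materials: (2R)-2-methylbutanoic acid 18 is bought enantiopure.

## Route

Step 1
Reactants: 1 4-bromo-2-methoxyphenol
Product: 2 (4-bromo-2-methoxyphenoxy)triisopropylsilane (Ar–Br)
Conditions: TIPSCl, imidazole, DMF, rt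
Reagents that add atoms: chlorotriisopropylsilane, CC(C)[Si](Cl)(C(C)C)C(C)C
Why: Silyl ether formation on a phenol; the bulky triisopropylsilyl group should survive the alkoxide, amine, hydride and organometallic reagents that follow and leave with fluoride at the end.

Step 2
Reactants: 3 vanillin (4-hydroxy-3-methoxybenzaldehyde)
Product: 4 3-methoxy-4-[(triisopropylsilyl)oxy]benzaldehyde (Ar–CHO)
Conditions: TIPSCl, imidazole, DMF, rt
Reagents that add atoms: chlorotriisopropylsilane, CC(C)[Si](Cl)(C(C)C)C(C)C
Why: Silyl ether formation on the phenol; the aldehyde is untouched.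

Step 3
Reactants: 4 3-methoxy-4-[(triisopropylsilyl)oxy]benzaldehyde
Product: 5 {3-methoxy-4-[(triisopropylsilyl)oxy]phenyl}methanol (Ar–CH2OH)
Conditions: NaBH4, THF–MeOH, 0 °C
Reagents that add atoms: none
Why: Borohydride reduction of an aryl aldehyde; short reaction time at 0 °C keeps the aryl silyl ether intact.

Step 4
Reactants: 5 {3-methoxy-4-[(triisopropylsilyl)oxy]phenyl}methanol; 6 3-bromoprop-1-yne (propargyl bromide)
Product: 7 {2-methoxy-4-[(prop-2-yn-1-yloxy)methyl]phenoxy}triisopropylsilane (Ar–CH2–O–CH2–C≡CH)
Conditions: NaH, THF, 0 °C; then 6, Bu4NI (cat.), 0 °C → rt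
Reagents that add atoms: none
Why: Williamson ether synthesis with a reactive propargylic bromide; the triisopropylsilyl ether resists silyl transfer to the benzylic alkoxide at this temperature, and the labile electron-rich benzyl bromide is avoided.

Step 5
Reactants: 2 (4-bromo-2-methoxyphenoxy)triisopropylsilane; 7 {2-methoxy-4-[(prop-2-yn-1-yloxy)methyl]phenoxy}triisopropylsilane
Product: 8 1-Ar-3-(Ar-methoxy)prop-1-yne (Ar–C≡C–CH2–O–CH2–Ar)
Conditions: Pd(PhCN)2Cl2 (3 mol %), [(t-Bu)3PH]BF4 (6 mol %), CuI (2 mol %), i-Pr2NH, dioxane, rt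
Reagents that add atoms: none
Why: Sonogashira coupling; the electron-rich aryl bromide needs the bulky trialkylphosphine to undergo oxidative addition at room temperature, and exclusion of air suppresses alkyne homocoupling.

Step 6
Reactants: 8 1-Ar-3-(Ar-methoxy)prop-1-yne
Product: 10 (1E)-1-Ar-2-iodo-3-(Ar-methoxy)prop-1-ene (Ar and I trans; Ar and CH2O cis), via vinylstannane 9 (not isolated)
Conditions: Pd(PPh3)2Cl2 (3 mol %), Bu3SnH (slow addition), THF, 0 °C → rt; then I2, CH2Cl2, −20 → 0 °C, dark
Reagents that add atoms: tributylstannane, CCCC[SnH](CCCC)CCCC (tin held only in 9); iodine, II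
Why: Palladium-catalysed syn-hydrostannation followed by iododestannylation with retention. Hydrogen should go to the aryl-bearing carbon and tin to the carbon next to the CH2O group, because the inductive pull of the propargylic oxygen and the donor arene polarise the alkyne in the same sense. Syn addition fixes Ar cis to the CH2O branch.

Step 7
Reactants: 10 (1E)-1-Ar-2-iodo-3-(Ar-methoxy)prop-1-ene; 11 methyl bromoacetate
Product: 13 methyl (3Z)-4-Ar-3-[(Ar-methoxy)methyl]but-3-enoate, via Reformatsky reagent 12 (not isolated)
Conditions: Zn dust (Me3SiCl-activated), 11, THF, 40 °C; then 10, Pd(PPh3)4 (5 mol %), THF–DMPU, 45 °C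
Reagents that add atoms: zinc, [Zn] (held only in 12)
Why: Negishi-type coupling of a Reformatsky reagent with a vinyl iodide, which proceeds with retention of alkene geometry; the weakly basic zinc enolate leaves the styrene-conjugated alkene in place.

Step 8
Reactants: 13 methyl (3Z)-4-Ar-3-[(Ar-methoxy)methyl]but-3-enoate
Product: 14 methyl (3Z)-2-diazo-4-Ar-3-[(Ar-methoxy)methyl]but-3-enoate
Conditions: 4-acetamidobenzenesulfonyl azide, DBU, MeCN, 0 °C, dark; product used at once
Reagents that add atoms: 4-acetamidobenzenesulfonyl azide, CC(=O)Nc1ccc(cc1)S(=O)(=O)N=[N+]=[N-]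
Why: Regitz-type diazo transfer to the vinylogously activated methylene of a but-3-enoate, the standard entry to vinyldiazoacetates. The (Z) geometry, with Ar next to the smaller CH2O branch, is also the less congested one, so the delocalised anion should not erode it.

Step 9
Reactants: 14 methyl (3Z)-2-diazo-4-Ar-3-[(Ar-methoxy)methyl]but-3-enoate
Product: 15 methyl (2R,3S,4Z)-2-Ar-4-(Ar-methylidene)oxolane-3-carboxylate (2,3-cis)
Conditions: Rh2(S-PTTL)4 (dirhodium tetrakis[N-phthaloyl-(S)-tert-leucinate], 1 mol %), PhMe, −60 → −30 °C, slow addition of 14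
Reagents that add atoms: none
Why: Proposed new method: loss of dinitrogen from 14 at the dirhodium catalyst should give a donor/acceptor vinylcarbenoid whose electrophilic carbon takes the benzylic ether hydrogen in a concerted, hydride-like three-centre insertion, the C–H bond being activated both by O1 and by the para-silyloxy arene; the closest known reaction type is the enantioselective intramolecular 1,5 C–H insertion of aryl(diazo)acetates into benzylic ether C–H bonds under chiral divalent-rhodium carboxylates (2-aryl-2,3-dihydrobenzofuran-3-carboxylates), of which a vinyl donor tethered through its own carbon is an untested extension. The oxolane closes by formation of C2–C3 as a 1,5-insertion through a five-membered cyclic transition state, the only ring size the tether allows, since the C5 hydrogens are 1,3 to the carbenoid and out of reach. C2 is set by the catalyst, whose chiral carboxylate pocket discriminates the two enantiotopic benzylic hydrogens. C3 is set in the same event by the geometry of approach: the benzylic arene should turn away from the dirhodium core and towards the ester, so the kinetic product is expected to be the 2,3-cis ester 15, as in the aryl series, and step 10 corrects it. Site selectivity against the methoxy, isopropyl and C5 hydrogens rests on the double activation and the 1,5 relationship. Chemoselectivity against indene formation rests on the (Z) geometry of 14, which holds the styryl arene anti to the carbenoid carbon; low temperature and slow addition should hold back cyclopropene formation and carbene dimerisation.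

Step 10
Reactants: 15 methyl (2R,3S,4Z)-2-Ar-4-(Ar-methylidene)oxolane-3-carboxylate (2,3-cis)
Product: 16 methyl (2R,3R,4Z)-2-Ar-4-(Ar-methylidene)oxolane-3-carboxylate (2,3-trans)
Conditions: DBU (0.1 equiv), PhMe, 0 °C → rt, stopped when 15 is consumed; AcOH quench
Reagents that add atoms: none
Why: Base-mediated epimerisation alpha to an ester through the dienolate, with kinetic reprotonation at the alpha carbon; the trans ester is favoured because it relieves the aryl/ester eclipsing. The cis epimer, with C3–H anti to the aryl group, should ionise faster, so the equilibration can be ended before the alkene drifts into conjugation with the ester.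

Step 11
Reactants: 16 methyl (2R,3R,4Z)-2-Ar-4-(Ar-methylidene)oxolane-3-carboxylate
Product: 17 [(2R,3S,4Z)-2-Ar-4-(Ar-methylidene)oxolan-3-yl]methanol
Conditions: i-Bu2AlH (2.5 equiv), CH2Cl2, −78 °C; Rochelle salt work-up
Reagents that add atoms: none
Why: Hydride reduction of the ester to the primary alcohol under Lewis-acidic, non-basic conditions, so C3 and the alkene position are not disturbed; the descriptor at C3 changes only because the priorities change.

Step 12
Reactants: 17 [(2R,3S,4Z)-2-Ar-4-(Ar-methylidene)oxolan-3-yl]methanol; 18 (2R)-2-methylbutanoic acid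
Product: 19 [(2R,3S,4Z)-2-Ar-4-(Ar-methylidene)oxolan-3-yl]methyl (2R)-2-methylbutanoate
Conditions: DCC, DMAP (0.1 equiv), CH2Cl2, 0 °C → rt
Reagents that add atoms: none
Why: Steglich esterification of an unhindered primary alcohol; a simple alpha-branched alkanoic acid does not form a ketene under carbodiimide activation, so its stereocentre should be retained.

Step 13
Reactants: 19 [(2R,3S,4Z)-2-Ar-4-(Ar-methylidene)oxolan-3-yl]methyl (2R)-2-methylbutanoate
Product: 20 [(2R,3S,4S)-2-Ar-4-(Ar-methyl)oxolan-3-yl]methyl (2R)-2-methylbutanoate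
Conditions: H2 (1 atm), 5% Rh/Al2O3, EtOAc, rt
Reagents that add atoms: none
Why: Heterogeneous hydrogenation of the exocyclic trisubstituted alkene. The acyloxymethyl group on the adjacent C3 shields its own face, so hydrogen should add anti to it and set C4 with the benzyl group cis to the C3 side chain. Rhodium on alumina is chosen over palladium because it is less prone to hydrogenolysis of the allylic C5–O1 and benzylic C2–O1 bonds and to alkene migration.

Step 14
Reactants: 20 [(2R,3S,4S)-2-Ar-4-(Ar-methyl)oxolan-3-yl]methyl (2R)-2-methylbutanoate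
Product: 21 [(2R,3S,4S)-2-(4-hydroxy-3-methoxyphenyl)-4-[(4-hydroxy-3-methoxyphenyl)methyl]oxolan-3-yl]methyl (2R)-2-methylbutanoate (target)
Conditions: Bu4NF, AcOH (1:1), THF, 0 °C
Reagents that add atoms: none
Why: Fluoride cleavage of the two aryl silyl ethers; acetic acid buffers the phenoxides so that the ester, its alpha stereocentre and the C2–O1 bond are not exposed to base or strong acid.

## Compound list

1 | 4-bromo-2-methoxyphenol | COc1cc(Br)ccc1O | starting material
2 | (4-bromo-2-methoxyphenoxy)triisopropylsilane | COc1cc(Br)ccc1O[Si](C(C)C)(C(C)C)C(C)C | intermediate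
3 | vanillin | COc1cc(C=O)ccc1O | starting material
4 | 3-methoxy-4-[(triisopropylsilyl)oxy]benzaldehyde | COc1cc(C=O)ccc1O[Si](C(C)C)(C(C)C)C(C)C | intermediate
5 | {3-methoxy-4-[(triisopropylsilyl)oxy]phenyl}methanol | COc1cc(CO)ccc1O[Si](C(C)C)(C(C)C)C(C)C | intermediate
6 | 3-bromoprop-1-yne | C#CCBr | starting material
7 | {2-methoxy-4-[(prop-2-yn-1-yloxy)methyl]phenoxy}triisopropylsilane | C#CCOCc1ccc(O[Si](C(C)C)(C(C)C)C(C)C)c(OC)c1 | intermediate
8 | 1-Ar-3-(Ar-methoxy)prop-1-yne | COc1cc(C#CCOCc2ccc(O[Si](C(C)C)(C(C)C)C(C)C)c(OC)c2)ccc1O[Si](C(C)C)(C(C)C)C(C)C | intermediate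
9 | tributyl[(1E)-1-Ar-3-(Ar-methoxy)prop-1-en-2-yl]stannane | CCCC[Sn](CCCC)(CCCC)/C(COCc1ccc(O[Si](C(C)C)(C(C)C)C(C)C)c(OC)c1)=C/c1ccc(O[Si](C(C)C)(C(C)C)C(C)C)c(OC)c1 | intermediate
10 | (1E)-1-Ar-2-iodo-3-(Ar-methoxy)prop-1-ene | I/C(COCc1ccc(O[Si](C(C)C)(C(C)C)C(C)C)c(OC)c1)=C/c1ccc(O[Si](C(C)C)(C(C)C)C(C)C)c(OC)c1 | intermediate
11 | methyl bromoacetate | COC(=O)CBr | starting material
12 | bromo(2-methoxy-2-oxoethyl)zinc | COC(=O)C[Zn]Br | intermediate
13 | methyl (3Z)-4-Ar-3-[(Ar-methoxy)methyl]but-3-enoate | COC(=O)C/C(COCc1ccc(O[Si](C(C)C)(C(C)C)C(C)C)c(OC)c1)=C/c1ccc(O[Si](C(C)C)(C(C)C)C(C)C)c(OC)c1 | intermediate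
14 | methyl (3Z)-2-diazo-4-Ar-3-[(Ar-methoxy)methyl]but-3-enoate | COC(=O)C(=[N+]=[N-])/C(COCc1ccc(O[Si](C(C)C)(C(C)C)C(C)C)c(OC)c1)=C/c1ccc(O[Si](C(C)C)(C(C)C)C(C)C)c(OC)c1 | intermediate
15 | methyl (2R,3S,4Z)-2-Ar-4-(Ar-methylidene)oxolane-3-carboxylate | COC(=O)[C@H]1/C(CO[C@H]1c1ccc(O[Si](C(C)C)(C(C)C)C(C)C)c(OC)c1)=C/c1ccc(O[Si](C(C)C)(C(C)C)C(C)C)c(OC)c1 | intermediate
16 | methyl (2R,3R,4Z)-2-Ar-4-(Ar-methylidene)oxolane-3-carboxylate | COC(=O)[C@@H]1/C(CO[C@H]1c1ccc(O[Si](C(C)C)(C(C)C)C(C)C)c(OC)c1)=C/c1ccc(O[Si](C(C)C)(C(C)C)C(C)C)c(OC)c1 | intermediate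
17 | [(2R,3S,4Z)-2-Ar-4-(Ar-methylidene)oxolan-3-yl]methanol | OC[C@@H]1/C(CO[C@H]1c1ccc(O[Si](C(C)C)(C(C)C)C(C)C)c(OC)c1)=C/c1ccc(O[Si](C(C)C)(C(C)C)C(C)C)c(OC)c1 | intermediate
18 | (2R)-2-methylbutanoic acid | CC[C@@H](C)C(=O)O | starting material
19 | [(2R,3S,4Z)-2-Ar-4-(Ar-methylidene)oxolan-3-yl]methyl (2R)-2-methylbutanoate | CC[C@@H](C)C(=O)OC[C@@H]1/C(CO[C@H]1c1ccc(O[Si](C(C)C)(C(C)C)C(C)C)c(OC)c1)=C/c1ccc(O[Si](C(C)C)(C(C)C)C(C)C)c(OC)c1 | intermediate
20 | [(2R,3S,4S)-2-Ar-4-(Ar-methyl)oxolan-3-yl]methyl (2R)-2-methylbutanoate | CC[C@@H](C)C(=O)OC[C@@H]1[C@H](Cc2ccc(O[Si](C(C)C)(C(C)C)C(C)C)c(OC)c2)CO[C@H]1c1ccc(O[Si](C(C)C)(C(C)C)C(C)C)c(OC)c1 | intermediate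
21 | [(2R,3S,4S)-2-(4-hydroxy-3-methoxyphenyl)-4-[(4-hydroxy-3-methoxyphenyl)methyl]oxolan-3-yl]methyl (2R)-2-methylbutanoate | CC[C@@H](C)C(=O)OC[C@@H]1[C@H](Cc2ccc(O)c(OC)c2)CO[C@H]1c1ccc(O)c(OC)c1 | target

## Step count and least certain steps

Total: 14 steps. Longest linear sequence: 13 steps (3 → 21, steps 2 to 14).

Step 9 (key step, Proposed new method). The carbenoid may be diverted before it reaches the C–H bond (closure of the vinylcarbenoid to a cyclopropene, attack on the ether oxygen, dimerisation), or the diazo ester may cyclise thermally to a pyrazole before use. The insertion may also discriminate poorly between the enantiotopic hydrogens, because a vinyl donor tethered through its own carbon presents the C–H bond to the catalyst pocket differently from the aryl precedent. A first response within the strategy is Rh2(DOSP)4 (dirhodium tetrakis[N-(4-dodecylphenylsulfonyl)prolinate], the enantiomer that furnishes the (2R) series) in a hydrocarbon solvent.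

The fallback uses known chemistry and closes the ring through C3–C4 instead. It sets out from aldehyde 4 and comes back at 20.
- Aldehyde 4 is treated with vinylmagnesium bromide (THF, −78 °C) to give racemic 1-Ar-prop-2-en-1-ol F1.
- Sharpless kinetic resolution (Ti(OiPr)4, L-(+)-diisopropyl tartrate, t-BuOOH, 4 Å sieves, CH2Cl2, −20 °C, stopped below half conversion) epoxidises the (R)-alcohol to the anti epoxy alcohol (S)-Ar[(2R)-oxiran-2-yl]methanol F2.
- O-Alkylation with 6 (NaH, THF, 0 °C) gives the propargyl ether (2R)-2-[(S)-Ar(prop-2-yn-1-yloxy)methyl]oxirane F3.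
- Sonogashira coupling with 2, as in step 5, gives the aryl alkyne (2R)-2-[(S)-Ar{[3-Ar-prop-2-yn-1-yl]oxy}methyl]oxirane F4.
- Cp2TiCl (trivalent titanium, from Cp2TiCl2 and Zn, THF, rt) opens the epoxide homolytically to the C3 radical. This closes 5-exo on the alkyne trans to the C2 aryl and, after hydrogen capture and mild acidic work-up, should give [(2R,3S,4E)-2-Ar-4-(Ar-methylidene)oxolan-3-yl]methanol F5, the alkene isomer of 17.
- Acylation with 18 as in step 12 gives [(2R,3S,4E)-2-Ar-4-(Ar-methylidene)oxolan-3-yl]methyl (2R)-2-methylbutanoate F6.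
- Hydrogenation as in step 13, in which the alkene geometry disappears, returns the route at 20.

Step 6. Tin may be delivered to the aryl-bearing carbon, since an arene can also direct hydrostannation. The vinylstannane may lose tin by protonation, or the vinyl iodide may isomerise under iodine. The fallback makes the regiochemistry unambiguous with an ester as the directing group. It sets out from 4 and 5 and comes back at 10.
- Corey–Fuchs olefination of 4 (CBr4, PPh3, CH2Cl2, 0 °C) gives [4-(2,2-dibromoethenyl)-2-methoxyphenoxy]triisopropylsilane F7.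
- n-BuLi (2 equiv, THF, −78 °C) followed by methyl chloroformate gives methyl 3-Ar-prop-2-ynoate F8.
- Palladium-catalysed hydrostannation (Pd(PPh3)4, Bu3SnH, THF, 0 °C) places tin alpha to the ester and gives methyl (2E)-3-Ar-2-(tributylstannyl)prop-2-enoate F9.
- Iodine converts it into methyl (2E)-2-iodo-3-Ar-prop-2-enoate F10.
- i-Bu2AlH (CH2Cl2, −78 °C) gives (2E)-2-iodo-3-Ar-prop-2-en-1-ol F11.
- Alcohol 5 is converted into [4-(bromomethyl)-2-methoxyphenoxy]triisopropylsilane F12 (CBr4, PPh3, CH2Cl2, 0 °C, used at once).
- Alkylation of the sodium alkoxide of F11 with F12 (NaH, THF–DMF, 0 °C) gives 10.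

Step 10. Protonation of the dienolate at the benzylic carbon would move the alkene into conjugation with the ester and erase C3, or the equilibration may stop short. The fallback does the epimerisation at the aldehyde oxidation level, where a much weaker base suffices. It sets out from 15 and comes back at 17.
- Full reduction with i-Bu2AlH gives the cis alcohol [(2R,3R,4Z)-2-Ar-4-(Ar-methylidene)oxolan-3-yl]methanol F13.
- Dess–Martin periodinane (NaHCO3, CH2Cl2, 0 °C) gives the cis aldehyde (2R,3S,4Z)-2-Ar-4-(Ar-methylidene)oxolane-3-carbaldehyde F14.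
- Brief exposure to Et3N (cat., CH2Cl2, 0 °C) converts it into the trans aldehyde (2R,3R,4Z)-2-Ar-4-(Ar-methylidene)oxolane-3-carbaldehyde F15.
- NaBH4 (MeOH, −20 °C) reduces it to 17.

Step 13. Facial selectivity may be poor, because the C2 aryl lies on the face that must receive hydrogen and only the adjacent C3 side chain opposes it. Hydrogenolysis of the allylic C5–O1 or benzylic C2–O1 bond, or alkene migration on the metal, may also interfere. The fallback hydrogenates a substrate with a bulkier C3 group and acylates afterwards. It sets out from 17 and comes back at 20.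
- TBSCl and imidazole (DMF) give tert-butyl{[(2R,3S,4Z)-2-Ar-4-(Ar-methylidene)oxolan-3-yl]methoxy}dimethylsilane F16.
- Hydrogenation as in step 13 gives tert-butyl{[(2R,3S,4S)-2-Ar-4-(Ar-methyl)oxolan-3-yl]methoxy}dimethylsilane F17.
- HF·pyridine buffered with pyridine (THF, 0 °C) removes the alkyl silyl ether in the presence of the aryl silyl ethers and gives [(2R,3S,4S)-2-Ar-4-(Ar-methyl)oxolan-3-yl]methanol F18.
- Esterification with 18 as in step 12 gives 20.

## Further compounds

F1 | step 9 | racemic 1-Ar-prop-2-en-1-ol | C=CC(O)c1ccc(O[Si](C(C)C)(C(C)C)C(C)C)c(OC)c1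
F2 | step 9 | (S)-Ar[(2R)-oxiran-2-yl]methanol | O[C@@H](c1ccc(O[Si](C(C)C)(C(C)C)C(C)C)c(OC)c1)[C@H]1CO1
F3 | step 9 | (2R)-2-[(S)-Ar(prop-2-yn-1-yloxy)methyl]oxirane | C#CCO[C@@H](c1ccc(O[Si](C(C)C)(C(C)C)C(C)C)c(OC)c1)[C@H]1CO1
F4 | step 9 | (2R)-2-[(S)-Ar{[3-Ar-prop-2-yn-1-yl]oxy}methyl]oxirane | COc1cc(C#CCO[C@@H](c2ccc(O[Si](C(C)C)(C(C)C)C(C)C)c(OC)c2)[C@H]2CO2)ccc1O[Si](C(C)C)(C(C)C)C(C)C
F5 | step 9 | [(2R,3S,4E)-2-Ar-4-(Ar-methylidene)oxolan-3-yl]methanol | OC[C@@H]1/C(CO[C@H]1c1ccc(O[Si](C(C)C)(C(C)C)C(C)C)c(OC)c1)=C\c1ccc(O[Si](C(C)C)(C(C)C)C(C)C)c(OC)c1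
F6 | step 9 | [(2R,3S,4E)-2-Ar-4-(Ar-methylidene)oxolan-3-yl]methyl (2R)-2-methylbutanoate | CC[C@@H](C)C(=O)OC[C@@H]1/C(CO[C@H]1c1ccc(O[Si](C(C)C)(C(C)C)C(C)C)c(OC)c1)=C\c1ccc(O[Si](C(C)C)(C(C)C)C(C)C)c(OC)c1
F7 | step 6 | [4-(2,2-dibromoethenyl)-2-methoxyphenoxy]triisopropylsilane | COc1cc(C=C(Br)Br)ccc1O[Si](C(C)C)(C(C)C)C(C)C
F8 | step 6 | methyl 3-Ar-prop-2-ynoate | COC(=O)C#Cc1ccc(O[Si](C(C)C)(C(C)C)C(C)C)c(OC)c1
F9 | step 6 | methyl (2E)-3-Ar-2-(tributylstannyl)prop-2-enoate | COC(=O)/C([Sn](CCCC)(CCCC)CCCC)=C\c1ccc(O[Si](C(C)C)(C(C)C)C(C)C)c(OC)c1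
F10 | step 6 | methyl (2E)-2-iodo-3-Ar-prop-2-enoate | COC(=O)/C(I)=C\c1ccc(O[Si](C(C)C)(C(C)C)C(C)C)c(OC)c1
F11 | step 6 | (2E)-2-iodo-3-Ar-prop-2-en-1-ol | OC/C(I)=C\c1ccc(O[Si](C(C)C)(C(C)C)C(C)C)c(OC)c1
F12 | step 6 | [4-(bromomethyl)-2-methoxyphenoxy]triisopropylsilane | COc1cc(CBr)ccc1O[Si](C(C)C)(C(C)C)C(C)C
F13 | step 10 | [(2R,3R,4Z)-2-Ar-4-(Ar-methylidene)oxolan-3-yl]methanol | OC[C@H]1/C(CO[C@H]1c1ccc(O[Si](C(C)C)(C(C)C)C(C)C)c(OC)c1)=C/c1ccc(O[Si](C(C)C)(C(C)C)C(C)C)c(OC)c1
F14 | step 10 | (2R,3S,4Z)-2-Ar-4-(Ar-methylidene)oxolane-3-carbaldehyde | O=C[C@H]1/C(CO[C@H]1c1ccc(O[Si](C(C)C)(C(C)C)C(C)C)c(OC)c1)=C/c1ccc(O[Si](C(C)C)(C(C)C)C(C)C)c(OC)c1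
F15 | step 10 | (2R,3R,4Z)-2-Ar-4-(Ar-methylidene)oxolane-3-carbaldehyde | O=C[C@@H]1/C(CO[C@H]1c1ccc(O[Si](C(C)C)(C(C)C)C(C)C)c(OC)c1)=C/c1ccc(O[Si](C(C)C)(C(C)C)C(C)C)c(OC)c1
F16 | step 13 | tert-butyl{[(2R,3S,4Z)-2-Ar-4-(Ar-methylidene)oxolan-3-yl]methoxy}dimethylsilane | CC(C)(C)[Si](C)(C)OC[C@@H]1/C(CO[C@H]1c1ccc(O[Si](C(C)C)(C(C)C)C(C)C)c(OC)c1)=C/c1ccc(O[Si](C(C)C)(C(C)C)C(C)C)c(OC)c1
F17 | step 13 | tert-butyl{[(2R,3S,4S)-2-Ar-4-(Ar-methyl)oxolan-3-yl]methoxy}dimethylsilane | CC(C)(C)[Si](C)(C)OC[C@@H]1[C@H](Cc2ccc(O[Si](C(C)C)(C(C)C)C(C)C)c(OC)c2)CO[C@H]1c1ccc(O[Si](C(C)C)(C(C)C)C(C)C)c(OC)c1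
F18 | step 13 | [(2R,3S,4S)-2-Ar-4-(Ar-methyl)oxolan-3-yl]methanol | OC[C@@H]1[C@H](Cc2ccc(O[Si](C(C)C)(C(C)C)C(C)C)c(OC)c2)CO[C@H]1c1ccc(O[Si](C(C)C)(C(C)C)C(C)C)c(OC)c1
A1 | alternative 1 | (3E,4R,5R)-5-Ar-3-(Ar-methylidene)-4-{[dimethyl(propan-2-yloxy)silyl]methyl}oxolan-2-one | CC(C)O[Si](C)(C)C[C@@H]1/C(=C\c2ccc(O[Si](C(C)C)(C(C)C)C(C)C)c(OC)c2)C(=O)O[C@H]1c1ccc(O[Si](C(C)C)(C(C)C)C(C)C)c(OC)c1
A2 | alternative 1 | (5R)-5-Ar-furan-2(5H)-one | O=C1C=C[C@@H](O1)c1ccc(O[Si](C(C)C)(C(C)C)C(C)C)c(OC)c1
A3 | alternative 2 | [(2R,3S,4S)-2-Ar-4-(Ar-methyl)oxolan-3-yl]methyl (2R)-2-methylbutanoate (identical with 20) | CC[C@@H](C)C(=O)OC[C@@H]1[C@H](Cc2ccc(O[Si](C(C)C)(C(C)C)C(C)C)c(OC)c2)CO[C@H]1c1ccc(O[Si](C(C)C)(C(C)C)C(C)C)c(OC)c1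
A4 | alternative 2 | (3S)-3-Ar-2-bromo-3-(prop-2-en-1-yloxy)propyl (2R)-2-methylbutanoate (either C2 epimer) | CC[C@@H](C)C(=O)OCC(Br)[C@@H](OCC=C)c1ccc(O[Si](C(C)C)(C(C)C)C(C)C)c(OC)c1
A5 | alternative 3 | (4S,5R)-5-Ar-4-{[(4-methoxyphenyl)methoxy]methyl}oxolan-3-one | COc1ccc(COC[C@@H]2C(=O)CO[C@H]2c2ccc(O[Si](C(C)C)(C(C)C)C(C)C)c(OC)c2)cc1
A6 | alternative 3 | (1R,2S)-1-Ar-2-{[(4-methoxyphenyl)methoxy]methyl}but-3-yn-1-ol | C#C[C@@H](COCc1ccc(OC)cc1)[C@@H](O)c1ccc(O[Si](C(C)C)(C(C)C)C(C)C)c(OC)c1
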